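The numbers of this flask are those of an exercise; the result is computed.

At the reading, 12 s after mixing, the target in each flask is wanted as a fraction of the substrate charged.

    2 second chain carrier → ended chains (k1 = 2.9 × 10⁷ L mol⁻¹ s⁻¹)
    substrate + second chain carrier → released group + first chain carrier (k2 = 76000 L mol⁻¹ s⁻¹)
    reagent + target → over-reaction product (k3 = 25 L mol⁻¹ s⁻¹)
    initiator → 2 initiating radical (k4 = 0.32 s⁻¹)
    substrate + initiating radical → capped initiator + first chain carrier (k5 = 5.1 × 10⁶ L mol⁻¹ s⁻¹)
    reagent + first chain carrier ⇌ target + second chain carrier (K6 = 0.52, k6 = 65000 L mol⁻¹ s⁻¹)

| setting | south-west | south-east | east | north | north-west |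
|---|---|---|---|---|---|
| substrate | 5.0 mM | 5.0 mM | 5.0 mM | 5.0 mM | 5.0 mM |
| reagent | 1.00 mM | 1.50 mM | 2.00 mM | 3.00 mM | 5.00 mM |
| initiator | 0.38 mM | 0.38 mM | 0.38 mM | 0.38 mM | 0.38 mM |
| time | 12 s | 12 s | 12 s | 12 s | 12 s |

- amount of target at the end, in percent of the substrate charged for south-west, south-east, east, north, north-west, in this order
- the shape of the row from first to last (falls all the way / falls, then rises / rises all the way / hardly changes / rises, then falls)

- a step written with two of one species runs at k times the square of its concentration and takes two of it each time
- "hardly changes" means that all values lie within two and a half points (for a concentration: within two and a half percent of the largest)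
- run time (south-west): 12 s

Initiator decays with a half-life of 2.2 s, and its radicals pass to substrate and start first chain carriers. Carriers end in pairs as second chain carrier. If ending balances the supply of radicals, second chain carrier starts near 0.00205 mM and falls at half the initiator's decay rate. Substrate then decays first-order under this falling level, and the exponent integrated to the reading is 0.830. By this reckoning the chain turns over 56.4 % of the substrate.

The weak link is the substrate taken directly by initiating radicals, 15.2 % of the charge when the whole initiator is counted, which that figure omits. These radicals are reckoned to arrive on average with 66.7 % of the exponent still ahead, so the share 57.5 % of them is counted as striking substrate that the chain does not reach. This gives 65.1 %, the chain capacity: the fraction of the substrate that can pass through the chain by the reading, each pass taking one reagent.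

The uptake starts at 0.204 s⁻¹, close to capacity times the initiator's decay constant, 0.208 s⁻¹. It is therefore drawn as an exponential approach to capacity at that constant.

Below capacity, reagent is the limiting reagent, and the large term is the target equal to its charge. Over-reaction is the correction. While the charge is being taken up, reagent and target overlap, and their product averages the charge squared over 6. The loss, reckoned with 25 L mol⁻¹ s⁻¹, is divided by one plus that constant times charge times half the time. Each over-reaction removes one target and one reagent, and the reckoning subtracts it twice. The north-west charge stands above capacity, so there the same overlap runs to the reading and is subtracted once from capacity.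

| Flask | Reagent over substrate | Uptake time | Target reckoned |
|---|---|---|---|
| south-west | 20.0 % | 1.15 s | 19.8 % |
| south-east | 30.0 % | 1.93 s | 29.3 % |
| east | 40.0 % | 2.98 s | 38.2 % |
| north | 60.0 % | 7.94 s | 50.8 % |
| north-west | 100 % | 12 s | 46.0 % |

The reckoned row rises to north and then falls.

The forecast gives 19.7 %, 29.4 %, 38.5 %, 52 % and 42 %, rises, then falls, holding that “the chain can't use all the reagent” in north-west, and its last point lies below the reckoning here.

The flasks give 19.8 %, 29.2 %, 37.9 %, 51.7 % and 46.1 %, rises, then falls.

In the north-west flask, substrate used by the reading is 65.5 % of its charge beside a capacity of 65.1 %, and 15 % of the reagent stands with over-reaction product at 19.3 % of the substrate. In the east flask, charged below capacity, reagent falls under 2.00 % of its charge at 3.55 s against the reckoned uptake time of 2.98 s, and at the reading it stands at 0 %.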